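**Retrosynthetic overview**

- Numbering: carotenoid locants. Ring B is the trihydroxy ring (C1 = CMe2, C2 = CH2, C3 = CHOH, C4 = CH2, C5 = C(OH)Me, C6 = C(OH) carrying the chain); ring A is the enyne ring (primed locants). The polyene is cut by two Wittig olefinations: C11'=C12' (ring A C15 phosphonium salt 21 + C10 dialdehyde 22) and then C11=C12 (C25 phosphonium salt 25 + ring B C15 aldehyde 15).
- Ring B side chain: C6–C7 by addition of the acetylide of enynol 11 to the C6 ketone 10, then trans-hydroalumination; C5–OH by Rubottom oxidation of a C5=C6 silyl enol ether; C3–OH by Baeyer–Villiger oxidation of a C3 acetyl group.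
- Ring construction: the cyclohexane is made once and first, by a catalytic enantioselective formal [4+2] addition of silyl dienol ether 4 (C1, C6, C5, C4) to but-3-en-2-one 5 (C2, C3), which forms C1–C2 and C3–C4 and gives 6. One portion of 6 becomes ring B, the other ring A (enol triflate 18, Sonogashira coupling with 11).
- Enabling feature: C6 of ring B is a latent ketone flanked by the gem-dimethyl carbon C1 and the methyl-bearing carbon C5, and the carbinol C3 sits para (1,4) to it. Ring B is therefore the adduct of a 2-silyloxy-1,3-diene C1=C6(O)–C5=C4 and a two-carbon acceptor C2=C3; ring A (C5'=C6', C3'–OH) has the same pattern.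
- Stereochemistry: C3 is set by the catalyst in the key step; C5 and C6 follow by substrate control; C3' is the same centre carried into ring A.

Key step: step 3

Remark: the (R)-prolinol-derived oxazaborolidine is chosen for step 3 from the accepted enone-binding model of this catalyst class, and the sense of induction with the new diene would have to be confirmed on the first run (the mirror-image catalyst is equally accessible); 11 and 22 are taken as commercial.

**Route**

Step 1
Reactants: 1 N-methoxy-N,2-dimethylpropanamide; 2 prop-1-en-2-ylmagnesium bromide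
Product: 3 2,4-dimethylpent-1-en-3-one
Conditions: THF, 0 °C; inverse quench into cold 1 M HCl
Reagents that add atoms: none
Why: Acylation of an organomagnesium reagent by an N-methoxy-N-methylamide stops at the chelated tetrahedral intermediate, and the acidic quench releases the enone while keeping the liberated amine protonated so that it cannot add to it.

Step 2
Reactants: 3 2,4-dimethylpent-1-en-3-one
Product: 4 tert-butyl[(2,4-dimethylpenta-1,3-dien-3-yl)oxy]dimethylsilane
Conditions: TBSOTf, Et3N, CH2Cl2, 0 °C → rt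
Reagents that add atoms: tert-butyldimethylsilyl trifluoromethanesulfonate, CC(C)(C)[Si](C)(C)OS(=O)(=O)C(F)(F)F
Why: Soft enolisation and O-silylation; the isopropyl methine is the only enolisable position, so a single cross-conjugated 2-silyloxydiene should form.

Step 3
Reactants: 4 tert-butyl[(2,4-dimethylpenta-1,3-dien-3-yl)oxy]dimethylsilane; 5 but-3-en-2-one
Product: 6 1-[(1R)-4-{[tert-butyl(dimethyl)silyl]oxy}-3,5,5-trimethylcyclohex-3-en-1-yl]ethan-1-one
Conditions: (R)-1-(2-methylphenyl)-3,3-diphenyltetrahydro-1H,3H-pyrrolo[1,2-c][1,3,2]oxazaborole (10 mol%), AlBr3 (8 mol%), CH2Cl2, −78 °C; Et3N quench, filtration through basic Al2O3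
Reagents that add atoms: none
Why: Proposed new method: the AlBr3-activated oxazaborolidinium ion binds but-3-en-2-one, whose β-carbon (C2) is attacked by the nucleophilic CMe2 terminus (C1) of the silyl dienol ether in a Mukaiyama–Michael step, and the boron enolate so formed (C3) closes onto C4 of the silyloxyallyl cation just created (6-endo-trig Michael-type closure of the one six-membered ring), that is, a strongly asynchronous formal [4+2] cycloaddition that ends in the silyl enol ether 6. The closest known reaction types are the AlBr3-based Lewis acid catalysed cycloadditions of fully substituted 2-silyloxydienes with enones and the oxazaborolidinium-catalysed enantioselective Diels–Alder reactions of 2-silyloxybutadienes with vinyl ketones; new is their combination on a diene whose nucleophilic terminus is tetrasubstituted. C3 is the only stereocentre formed and is controlled by the catalyst, which shields one enantioface of the bound enone so that both bonds form on the same face before the C2–C3 bond can rotate. Regioselectivity (acetyl para to the silyloxy carbon) is secured by the polarisation of the enol ether, since only C1 is nucleophilic and only C4 becomes electrophilic, and the gem-dimethyl group, which forbids a concerted s-cis pathway, is tolerated because the first bond forms stepwise. The step needs high enantioselectivity and ring closure in preference to arrest at the open Michael adduct, both of which low temperature and the non-nucleophilic counter-ion should favour.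

Step 4
Reactants: 6 1-[(1R)-4-{[tert-butyl(dimethyl)silyl]oxy}-3,5,5-trimethylcyclohex-3-en-1-yl]ethan-1-one
Product: 8 (1S,3S)-3-{[tert-butyl(dimethyl)silyl]oxy}-3,5,5-trimethyl-4-oxocyclohexyl acetate, via silyloxy diketone 7 (not isolated)
Conditions: mCPBA (3.5 equiv), NaHCO3, CH2Cl2, −20 °C → rt
Reagents that add atoms: 3-chloroperoxybenzoic acid, OOC(=O)c1cccc(Cl)c1
Why: Rubottom oxidation, in which the peracid should attack the silyl enol ether anti to the pseudoaxial C1 methyl of the half-chair with equatorial C3 acetyl, so that after 1,4-silyl shift the C5 oxygen is cis to the C3 substituent; the excess peracid then converts the methyl ketone into the acetate by Baeyer–Villiger oxidation with retention at C3, the now 2,2,6,6-tetrasubstituted ring ketone being too hindered to react.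

Step 5
Reactants: 8 (1S,3S)-3-{[tert-butyl(dimethyl)silyl]oxy}-3,5,5-trimethyl-4-oxocyclohexyl acetate
Product: 10 (2S,4S)-2,4-dihydroxy-2,6,6-trimethylcyclohexan-1-one, via hydroxy ketone acetate 9 (not isolated)
Conditions: Bu4NF, THF, −20 °C; then MeOH, K2CO3 (cat.), 0 °C; aq. NH4Cl
Reagents that add atoms: none
Why: Fluoride cleavage of the tertiary silyl ether followed by base-catalysed transesterification of the acetate (Zemplén type); the ketone has no α-hydrogen and no stereocentre is touched.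

Step 6
Reactants: 10 (2S,4S)-2,4-dihydroxy-2,6,6-trimethylcyclohexan-1-one; 11 (2E)-3-methylpent-2-en-4-yn-1-ol
Product: 13 (1R,2S,4S)-1-[(3E)-5-hydroxy-3-methylpent-3-en-1-yn-1-yl]-2,6,6-trimethylcyclohexane-1,2,4-triol, via dilithio enynol 12 (not isolated)
Conditions: 11 (4 equiv), n-BuLi (8 equiv), THF, −78 → 0 °C; then 10, −78 → −20 °C; aq. NH4Cl
Reagents that add atoms: none
Why: 1,2-Addition of a lithium acetylide to a non-enolisable ketone under chelation and steric control: in the lithium-chelated chair with the C3 and C5 oxygens equatorial, the axial methyls at C1 and C5 close one face, so the acetylide should enter axially from the other and leave the C6 hydroxyl trans to the C5 and C3 hydroxyls.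

Step 7
Reactants: 13 (1R,2S,4S)-1-[(3E)-5-hydroxy-3-methylpent-3-en-1-yn-1-yl]-2,6,6-trimethylcyclohexane-1,2,4-triol
Product: 14 (1S,2S,4S)-1-[(1E,3E)-5-hydroxy-3-methylpenta-1,3-dien-1-yl]-2,6,6-trimethylcyclohexane-1,2,4-triol
Conditions: NaAlH2(OCH2CH2OMe)2 (excess), THF, 0 °C → rt; aq. potassium sodium tartrate
Reagents that add atoms: none
Why: Alkoxide-directed trans-hydroalumination of the tertiary propargylic alcohol and protonolysis should give only the (E)-alkene at C7=C8 and leave the trisubstituted C9=C10 bond alone.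

Step 8
Reactants: 14 (1S,2S,4S)-1-[(1E,3E)-5-hydroxy-3-methylpenta-1,3-dien-1-yl]-2,6,6-trimethylcyclohexane-1,2,4-triol
Product: 15 (2E,4E)-3-methyl-5-[(1S,2S,4S)-1,2,4-trihydroxy-2,6,6-trimethylcyclohexyl]penta-2,4-dienal
Conditions: MnO2, acetone, rt
Reagents that add atoms: none
Why: Allylic oxidation by MnO2 is selective for the primary dienylic alcohol over the saturated secondary and the tertiary hydroxyls.

Step 9
Reactants: 6 1-[(1R)-4-{[tert-butyl(dimethyl)silyl]oxy}-3,5,5-trimethylcyclohex-3-en-1-yl]ethan-1-one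
Product: 16 (4R)-4-acetyl-2,2,6-trimethylcyclohexan-1-one (mixture of epimers at the methyl-bearing ring carbon)
Conditions: Bu4NF, AcOH (1:1), THF, 0 °C
Reagents that add atoms: none
Why: Fluoride cleavage of the silyl enol ether with buffered protonation of the enolate, so that the acetyl-bearing stereocentre is not enolised; the new methyl-bearing centre is inconsequential because it becomes sp2 again in step 11.

Step 10
Reactants: 16 (4R)-4-acetyl-2,2,6-trimethylcyclohexan-1-one
Product: 17 (1R)-3,3,5-trimethyl-4-oxocyclohexyl acetate (mixture of epimers at the methyl-bearing ring carbon)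
Conditions: mCPBA, NaHCO3, CH2Cl2, 0 °C → rt
Reagents that add atoms: 3-chloroperoxybenzoic acid, OOC(=O)c1cccc(Cl)c1
Why: Baeyer–Villiger oxidation in which the unhindered methyl ketone should react before the ring ketone flanked by a quaternary and a tertiary carbon, the secondary ring carbon migrating with retention so that C3' keeps its configuration.

Step 11
Reactants: 17 (1R)-3,3,5-trimethyl-4-oxocyclohexyl acetate
Product: 18 (1R)-3,5,5-trimethyl-4-{[(trifluoromethyl)sulfonyl]oxy}cyclohex-3-en-1-yl acetate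
Conditions: Tf2O, 2,6-di-tert-butyl-4-methylpyridine, CH2Cl2, 0 °C → rt
Reagents that add atoms: trifluoromethanesulfonic anhydride, FC(F)(F)S(=O)(=O)OS(=O)(=O)C(F)(F)F
Why: Enol triflate formation by O-triflation and loss of the only α-hydrogen under a non-nucleophilic base, so that both epimers of 17 converge on one tetrasubstituted enol triflate and the acetate is untouched.

Step 12
Reactants: 18 (1R)-3,5,5-trimethyl-4-{[(trifluoromethyl)sulfonyl]oxy}cyclohex-3-en-1-yl acetate; 11 (2E)-3-methylpent-2-en-4-yn-1-ol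
Product: 19 (1R)-4-[(3E)-5-hydroxy-3-methylpent-3-en-1-yn-1-yl]-3,5,5-trimethylcyclohex-3-en-1-yl acetate
Conditions: Pd(PPh3)4 (5 mol%), CuI (10 mol%), iPr2NH, DMF, rt
Reagents that add atoms: none
Why: Sonogashira coupling of an enol triflate with a terminal alkyne installs the C6'–C7' bond and the C5'=C6' double bond regiospecifically, without touching the (E)-alkene of 11.

Step 13
Reactants: 19 (1R)-4-[(3E)-5-hydroxy-3-methylpent-3-en-1-yn-1-yl]-3,5,5-trimethylcyclohex-3-en-1-yl acetate
Product: 21 {(2E)-5-[(4R)-4-(acetyloxy)-2,6,6-trimethylcyclohex-1-en-1-yl]-3-methylpent-2-en-4-yn-1-yl}(triphenyl)phosphonium bromide, via allylic bromide 20 (not isolated)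
Conditions: CBr4, PPh3 (2.5 equiv), CH2Cl2, 0 °C → rt
Reagents that add atoms: triphenylphosphine, c1ccc(cc1)P(c1ccccc1)c1ccccc1; tetrabromomethane, BrC(Br)(Br)Br
Why: Appel bromination (SN2 on the alkoxyphosphonium ion, no free allyl cation, so the 9'E geometry should be kept) followed by SN2 quaternisation of the excess phosphine by the primary allylic bromide.

Step 14
Reactants: 21 {(2E)-5-[(4R)-4-(acetyloxy)-2,6,6-trimethylcyclohex-1-en-1-yl]-3-methylpent-2-en-4-yn-1-yl}(triphenyl)phosphonium bromide; 22 (2E,4E,6E)-2,7-dimethylocta-2,4,6-trienedial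
Product: 23 (2E,4E,6E,8E,10E)-13-[(4R)-4-(acetyloxy)-2,6,6-trimethylcyclohex-1-en-1-yl]-2,7,11-trimethyltrideca-2,4,6,8,10-pentaen-12-ynal
Conditions: 22 (3 equiv), 1,2-epoxybutane, EtOH, 70 °C; then heptane, 80 °C
Reagents that add atoms: none
Why: Wittig olefination with the ylide generated under neutral conditions, the excess dialdehyde securing mono-olefination, and thermal equilibration of the new C11'=C12' bond to E.

Step 15
Reactants: 23 (2E,4E,6E,8E,10E)-13-[(4R)-4-(acetyloxy)-2,6,6-trimethylcyclohex-1-en-1-yl]-2,7,11-trimethyltrideca-2,4,6,8,10-pentaen-12-ynal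
Product: 24 (1R)-4-[(3E,5E,7E,9E,11E)-13-hydroxy-3,8,12-trimethyltrideca-3,5,7,9,11-pentaen-1-yn-1-yl]-3,5,5-trimethylcyclohex-3-en-1-yl acetate
Conditions: NaBH4, MeOH/THF, −20 °C
Reagents that add atoms: none
Why: Chemoselective 1,2-reduction of the conjugated aldehyde by borohydride at low temperature, at which the acetate survives.

Step 16
Reactants: 24 (1R)-4-[(3E,5E,7E,9E,11E)-13-hydroxy-3,8,12-trimethyltrideca-3,5,7,9,11-pentaen-1-yn-1-yl]-3,5,5-trimethylcyclohex-3-en-1-yl acetate
Product: 25 {(2E,4E,6E,8E,10E)-13-[(4R)-4-(acetyloxy)-2,6,6-trimethylcyclohex-1-en-1-yl]-2,7,11-trimethyltrideca-2,4,6,8,10-pentaen-12-yn-1-yl}(triphenyl)phosphonium bromide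
Conditions: PPh3·HBr, MeOH, rt
Reagents that add atoms: triphenylphosphine hydrobromide, [Br-].[PH+](c1ccccc1)(c1ccccc1)c1ccccc1
Why: Phosphonium salt formation from a polyenyl allylic alcohol by acid-mediated substitution with capture of the phosphine at the terminal carbon, the standard preparation of polyenyl Wittig salts from retinol-type alcohols.

Step 17
Reactants: 25 {(2E,4E,6E,8E,10E)-13-[(4R)-4-(acetyloxy)-2,6,6-trimethylcyclohex-1-en-1-yl]-2,7,11-trimethyltrideca-2,4,6,8,10-pentaen-12-yn-1-yl}(triphenyl)phosphonium bromide; 15 (2E,4E)-3-methyl-5-[(1S,2S,4S)-1,2,4-trihydroxy-2,6,6-trimethylcyclohexyl]penta-2,4-dienal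
Product: 27 (3S,5S,6S,3'R)-7',8'-didehydro-5,6-dihydro-β,β-carotene-3,5,6,3'-tetrol, via 3'-O-acetyl tetrol 26 (not isolated)
Conditions: NaOMe (3 equiv), MeOH/CH2Cl2, 0 °C → rt; then EtOAc, 60 °C
Reagents that add atoms: none
Why: Wittig olefination forms C11=C12 in the presence of the free hydroxyls, the excess methoxide then removes the 3'-acetate by transesterification (Zemplén type), and gentle heating should equilibrate the new double bond to E.

**Compound list**

1 | N-methoxy-N,2-dimethylpropanamide | CC(C)C(=O)N(C)OC | starting material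
2 | prop-1-en-2-ylmagnesium bromide | CC(=C)[Mg]Br | starting material
3 | 2,4-dimethylpent-1-en-3-one | CC(C)C(=O)C(C)=C | intermediate
4 | tert-butyl[(2,4-dimethylpenta-1,3-dien-3-yl)oxy]dimethylsilane | CC(C)=C(O[Si](C)(C)C(C)(C)C)C(C)=C | intermediate
5 | but-3-en-2-one | CC(=O)C=C | starting material
6 | 1-[(1R)-4-{[tert-butyl(dimethyl)silyl]oxy}-3,5,5-trimethylcyclohex-3-en-1-yl]ethan-1-one | CC1=C(O[Si](C)(C)C(C)(C)C)C(C)(C)C[C@H](C(C)=O)C1 | intermediate
7 | (2S,4S)-4-acetyl-2-{[tert-butyl(dimethyl)silyl]oxy}-2,6,6-trimethylcyclohexan-1-one (not isolated) | O=C1C(C)(C)C[C@H](C(C)=O)C[C@]1(C)O[Si](C)(C)C(C)(C)C | intermediate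
8 | (1S,3S)-3-{[tert-butyl(dimethyl)silyl]oxy}-3,5,5-trimethyl-4-oxocyclohexyl acetate | O=C1C(C)(C)C[C@H](OC(C)=O)C[C@]1(C)O[Si](C)(C)C(C)(C)C | intermediate
9 | (1S,3S)-3-hydroxy-3,5,5-trimethyl-4-oxocyclohexyl acetate (not isolated) | O=C1C(C)(C)C[C@H](OC(C)=O)C[C@]1(C)O | intermediate
10 | (2S,4S)-2,4-dihydroxy-2,6,6-trimethylcyclohexan-1-one | O=C1C(C)(C)C[C@H](O)C[C@]1(C)O | intermediate
11 | (2E)-3-methylpent-2-en-4-yn-1-ol | C#C/C(C)=C/CO | starting material
12 | dilithium salt of (2E)-3-methylpent-2-en-4-yn-1-ol, O-lithio and C5-lithio (not isolated) | [Li]OC/C=C(C)/C#C[Li] | intermediate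
13 | (1R,2S,4S)-1-[(3E)-5-hydroxy-3-methylpent-3-en-1-yn-1-yl]-2,6,6-trimethylcyclohexane-1,2,4-triol | OC/C=C(C)/C#C[C@]1(O)C(C)(C)C[C@H](O)C[C@]1(C)O | intermediate
14 | (1S,2S,4S)-1-[(1E,3E)-5-hydroxy-3-methylpenta-1,3-dien-1-yl]-2,6,6-trimethylcyclohexane-1,2,4-triol | OC/C=C(C)/C=C/[C@]1(O)C(C)(C)C[C@H](O)C[C@]1(C)O | intermediate
15 | (2E,4E)-3-methyl-5-[(1S,2S,4S)-1,2,4-trihydroxy-2,6,6-trimethylcyclohexyl]penta-2,4-dienal | O=C/C=C(C)/C=C/[C@]1(O)C(C)(C)C[C@H](O)C[C@]1(C)O | intermediate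
16 | (4R)-4-acetyl-2,2,6-trimethylcyclohexan-1-one, epimer mixture at the methyl-bearing carbon | CC1C(=O)C(C)(C)C[C@H](C(C)=O)C1 | intermediate
17 | (1R)-3,3,5-trimethyl-4-oxocyclohexyl acetate, epimer mixture at the methyl-bearing carbon | CC1C(=O)C(C)(C)C[C@H](OC(C)=O)C1 | intermediate
18 | (1R)-3,5,5-trimethyl-4-{[(trifluoromethyl)sulfonyl]oxy}cyclohex-3-en-1-yl acetate | CC1=C(OS(=O)(=O)C(F)(F)F)C(C)(C)C[C@H](OC(C)=O)C1 | intermediate
19 | (1R)-4-[(3E)-5-hydroxy-3-methylpent-3-en-1-yn-1-yl]-3,5,5-trimethylcyclohex-3-en-1-yl acetate | CC1=C(C#C/C(C)=C/CO)C(C)(C)C[C@H](OC(C)=O)C1 | intermediate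
20 | (1R)-4-[(3E)-5-bromo-3-methylpent-3-en-1-yn-1-yl]-3,5,5-trimethylcyclohex-3-en-1-yl acetate (not isolated) | CC1=C(C#C/C(C)=C/CBr)C(C)(C)C[C@H](OC(C)=O)C1 | intermediate
21 | {(2E)-5-[(4R)-4-(acetyloxy)-2,6,6-trimethylcyclohex-1-en-1-yl]-3-methylpent-2-en-4-yn-1-yl}(triphenyl)phosphonium bromide | CC1=C(C#C/C(C)=C/C[P+](c2ccccc2)(c2ccccc2)c2ccccc2)C(C)(C)C[C@H](OC(C)=O)C1.[Br-] | intermediate
22 | (2E,4E,6E)-2,7-dimethylocta-2,4,6-trienedial | O=C/C(C)=C/C=C/C=C(C)/C=O | starting material
23 | (2E,4E,6E,8E,10E)-13-[(4R)-4-(acetyloxy)-2,6,6-trimethylcyclohex-1-en-1-yl]-2,7,11-trimethyltrideca-2,4,6,8,10-pentaen-12-ynal | CC1=C(C#C/C(C)=C/C=C/C(C)=C/C=C/C=C(C)/C=O)C(C)(C)C[C@H](OC(C)=O)C1 | intermediate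
24 | (1R)-4-[(3E,5E,7E,9E,11E)-13-hydroxy-3,8,12-trimethyltrideca-3,5,7,9,11-pentaen-1-yn-1-yl]-3,5,5-trimethylcyclohex-3-en-1-yl acetate | CC1=C(C#C/C(C)=C/C=C/C(C)=C/C=C/C=C(C)/CO)C(C)(C)C[C@H](OC(C)=O)C1 | intermediate
25 | {(2E,4E,6E,8E,10E)-13-[(4R)-4-(acetyloxy)-2,6,6-trimethylcyclohex-1-en-1-yl]-2,7,11-trimethyltrideca-2,4,6,8,10-pentaen-12-yn-1-yl}(triphenyl)phosphonium bromide | CC1=C(C#C/C(C)=C/C=C/C(C)=C/C=C/C=C(C)/C[P+](c2ccccc2)(c2ccccc2)c2ccccc2)C(C)(C)C[C@H](OC(C)=O)C1.[Br-] | intermediate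
26 | (3S,5S,6S,3'R)-3'-(acetyloxy)-7',8'-didehydro-5,6-dihydro-β,β-carotene-3,5,6-triol (not isolated) | CC1=C(C#C/C(C)=C/C=C/C(C)=C/C=C/C=C(C)/C=C/C=C(C)/C=C/[C@]2(O)C(C)(C)C[C@H](O)C[C@]2(C)O)C(C)(C)C[C@H](OC(C)=O)C1 | intermediate
27 | (3S,5S,6S,3'R)-7',8'-didehydro-5,6-dihydro-β,β-carotene-3,5,6,3'-tetrol | CC1=C(C#C/C(C)=C/C=C/C(C)=C/C=C/C=C(C)/C=C/C=C(C)/C=C/[C@]2(O)C(C)(C)C[C@H](O)C[C@]2(C)O)C(C)(C)C[C@H](O)C1 | target

**Step count**

Total step count: 17.
Longest linear sequence: 12 steps (steps 1, 2, 3, 9, 10, 11, 12, 13, 14, 15, 16, 17).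

**Steps most likely to fail**

1. Step 3 (Proposed new method). What may go wrong: poor enantiofacial discrimination, or arrest at the open-chain Michael adduct without ring closure. Fallback with known, auxiliary-controlled chemistry, setting out from 4 and rejoining at 6: (4R)-4-benzyl-1,3-oxazolidin-2-one is N-acylated with acryloyl chloride to (4R)-4-benzyl-3-(prop-2-enoyl)-1,3-oxazolidin-2-one F1. F1 and 4 are combined with Et2AlCl (CH2Cl2, −78 °C) in the auxiliary-controlled Lewis acid Diels–Alder addition (chelated s-cis acrylimide, attack anti to the benzyl group) to give (4R)-4-benzyl-3-{[(1R)-4-{[tert-butyl(dimethyl)silyl]oxy}-3,5,5-trimethylcyclohex-3-en-1-yl]carbonyl}-1,3-oxazolidin-2-one F2. Transamidation (MeONHMe·HCl, AlMe3, CH2Cl2, 0 °C) gives (1R)-4-{[tert-butyl(dimethyl)silyl]oxy}-N-methoxy-N,3,5,5-tetramethylcyclohex-3-ene-1-carboxamide F3, and MeMgBr (THF, 0 °C) converts F3 into 6.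

2. Step 4. What may go wrong: poor facial selectivity in the epoxidation of the silyl enol ether, giving the C5 epimer. Fallback with reagent control, setting out from 18 and rejoining at 14:
 - 18 is methoxycarbonylated (Pd(OAc)2, PPh3, CO, MeOH, Et3N) to methyl (4R)-4-(acetyloxy)-2,6,6-trimethylcyclohex-1-ene-1-carboxylate F4.
 - (iBu)2AlH reduces ester and acetate to (1R)-4-(hydroxymethyl)-3,5,5-trimethylcyclohex-3-en-1-ol F5.
 - Sharpless epoxidation (Ti(OiPr)4, D-(−)-diethyl tartrate, tBuOOH) should place the epoxide oxygen anti to the ring hydroxyl, giving (1R,3S,6R)-6-(hydroxymethyl)-1,5,5-trimethyl-7-oxabicyclo[4.1.0]heptan-3-ol F6.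
 - Selective oxidation of the primary alcohol (TEMPO, PhI(OAc)2) gives (1S,4S,6R)-4-hydroxy-2,2,6-trimethyl-7-oxabicyclo[4.1.0]heptane-1-carbaldehyde F7.
 - Horner–Wadsworth–Emmons olefination with triethyl 3-methyl-4-phosphonobut-2-enoate (LiN(SiMe3)2, THF) gives ethyl (2E,4E)-5-[(1S,4S,6R)-4-hydroxy-2,2,6-trimethyl-7-oxabicyclo[4.1.0]heptan-1-yl]-3-methylpenta-2,4-dienoate F8.
 - Aqueous HClO4 in THF opens the epoxide at C5 with inversion (the dienoate disfavours ionisation at C6) to ethyl (2E,4E)-3-methyl-5-[(1S,2S,4S)-1,2,4-trihydroxy-2,6,6-trimethylcyclohexyl]penta-2,4-dienoate F9.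
 - (iBu)2AlH reduces F9 to 14.

3. Step 10. What may go wrong: competing Baeyer–Villiger oxidation of the ring ketone. Fallback that removes the second ketone before the peracid step, setting out from 16 and rejoining at 18: the unhindered methyl ketone is ketalised selectively (1,2-bis(trimethylsilyloxy)ethane, TMSOTf cat., CH2Cl2, −78 °C) to (4R)-2,2,6-trimethyl-4-(2-methyl-1,3-dioxolan-2-yl)cyclohexan-1-one F10. The ring ketone is converted into its enol triflate (KN(SiMe3)2, PhNTf2, THF, −78 °C), (4R)-2,6,6-trimethyl-4-(2-methyl-1,3-dioxolan-2-yl)cyclohex-1-en-1-yl trifluoromethanesulfonate F11. Mild acid (aq. HCl, THF, 0 °C) releases (4R)-4-acetyl-2,6,6-trimethylcyclohex-1-en-1-yl trifluoromethanesulfonate F12, and Baeyer–Villiger oxidation (mCPBA, NaHCO3, CH2Cl2), now with only the electron-poor enol triflate as a second π system, gives 18.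

**Further compounds**

F1 | step 3 | (4R)-4-benzyl-3-(prop-2-enoyl)-1,3-oxazolidin-2-one | C=CC(=O)N1[C@H](Cc2ccccc2)COC1=O
F2 | step 3 | (4R)-4-benzyl-3-{[(1R)-4-{[tert-butyl(dimethyl)silyl]oxy}-3,5,5-trimethylcyclohex-3-en-1-yl]carbonyl}-1,3-oxazolidin-2-one | CC1=C(O[Si](C)(C)C(C)(C)C)C(C)(C)C[C@H](C(=O)N2[C@H](Cc3ccccc3)COC2=O)C1
F3 | step 3 | (1R)-4-{[tert-butyl(dimethyl)silyl]oxy}-N-methoxy-N,3,5,5-tetramethylcyclohex-3-ene-1-carboxamide | CC1=C(O[Si](C)(C)C(C)(C)C)C(C)(C)C[C@H](C(=O)N(C)OC)C1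
F4 | step 4 | methyl (4R)-4-(acetyloxy)-2,6,6-trimethylcyclohex-1-ene-1-carboxylate | CC1=C(C(=O)OC)C(C)(C)C[C@H](OC(C)=O)C1
F5 | step 4 | (1R)-4-(hydroxymethyl)-3,5,5-trimethylcyclohex-3-en-1-ol | CC1=C(CO)C(C)(C)C[C@H](O)C1
F6 | step 4 | (1R,3S,6R)-6-(hydroxymethyl)-1,5,5-trimethyl-7-oxabicyclo[4.1.0]heptan-3-ol | OC[C@@]12O[C@]1(C)C[C@@H](O)CC2(C)C
F7 | step 4 | (1S,4S,6R)-4-hydroxy-2,2,6-trimethyl-7-oxabicyclo[4.1.0]heptane-1-carbaldehyde | O=C[C@@]12O[C@]1(C)C[C@@H](O)CC2(C)C
F8 | step 4 | ethyl (2E,4E)-5-[(1S,4S,6R)-4-hydroxy-2,2,6-trimethyl-7-oxabicyclo[4.1.0]heptan-1-yl]-3-methylpenta-2,4-dienoate | CCOC(=O)/C=C(C)/C=C/[C@@]12O[C@]1(C)C[C@@H](O)CC2(C)C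
F9 | step 4 | ethyl (2E,4E)-3-methyl-5-[(1S,2S,4S)-1,2,4-trihydroxy-2,6,6-trimethylcyclohexyl]penta-2,4-dienoate | CCOC(=O)/C=C(C)/C=C/[C@]1(O)C(C)(C)C[C@H](O)C[C@]1(C)O
F10 | step 10 | (4R)-2,2,6-trimethyl-4-(2-methyl-1,3-dioxolan-2-yl)cyclohexan-1-one | CC1C(=O)C(C)(C)C[C@H](C2(C)OCCO2)C1
F11 | step 10 | (4R)-2,6,6-trimethyl-4-(2-methyl-1,3-dioxolan-2-yl)cyclohex-1-en-1-yl trifluoromethanesulfonate | CC1=C(OS(=O)(=O)C(F)(F)F)C(C)(C)C[C@H](C2(C)OCCO2)C1
F12 | step 10 | (4R)-4-acetyl-2,6,6-trimethylcyclohex-1-en-1-yl trifluoromethanesulfonate | CC1=C(OS(=O)(=O)C(F)(F)F)C(C)(C)C[C@H](C(C)=O)C1
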